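**Retrosynthetic overview**

- Feature: ring B is a hexasubstituted benzene whose free phenol carbon (between the CH2OH carbon and the lactone-carbonyl carbon) lies para to the carbon carrying the diaryl-ether oxygen, with the ester oxygen next to that carbon. This is a fully substituted hydroquinone with three differentiated oxygens, the pattern a squarate-derived cyclobutenone gives on ring expansion.
- Endgame: the (S)-lactol comes from an (R)-benzyl carbonate made by dynamic kinetic resolution of the 3-hydroxyphthalide; the lactol comes from an aryl acid next to a masked aldehyde.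
- Central ring: seven-membered lactone from a hydroxy acid; diaryl ether by SNAr of the ring-B phenoxide on a ready-made 2-fluoro-3-formylbenzoate (ring A).
- Ring B: thermolysis of a 4-alkenyl-4-silyloxycyclobutenone (4π opening, 6π closure), assembled from diallyl squarate, MOMOCH2Li and an α-lithiated (Z)-iodo-enal acetal.
- Ring order: ring B (step 7), then the dioxepinone ring (ether in step 14, lactone in step 18), then the γ-lactol ring (step 21).

Key step: step 7

Remark on the chemistry: the lactol carbon is a hemiacetal that epimerises by ring–chain tautomerism under base, so its configuration is fixed as a carbonate and released only in the last, neutral step; the product is to be kept away from base.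

Protecting-group plan: allyl on the squarate oxygen and on the ring-A carboxyl (Pd(0)); benzyl on both phenols and a benzyl carbonate on the lactol (final hydrogenolysis); MOM on the two CH2OH groups; PMB on the carbon that is oxidised to the lactone carbonyl.

**Route**

Step 1
Reactants: 1 3,3-diethoxyprop-1-yne; 2 formaldehyde (as paraformaldehyde)
Product: 3 4,4-diethoxybut-2-yn-1-ol
Conditions: n-BuLi, THF, −78 °C; (CH2O)n, −78 °C → rt; H2O
Reagents that add atoms: none
Why: Addition of the lithium acetylide to formaldehyde (alkynylation); the acetal is inert to the base.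

Step 2
Reactants: 3 4,4-diethoxybut-2-yn-1-ol
Product: 4 (2Z)-4,4-diethoxy-3-iodobut-2-en-1-ol
Conditions: Red-Al, THF, 0 °C; EtOAc; then I2, −78 → 0 °C; aq. Rochelle salt/Na2S2O3
Reagents that add atoms: iodine, II
Why: Alkoxide-directed trans-hydroalumination of the propargylic alcohol puts hydride on C2 and aluminium on C3 through a five-membered oxa-aluminacycle, and iodinolysis with retention should give the (Z)-3-iodoalkenol with iodine cis to CH2OH.

Step 3
Reactants: 4 (2Z)-4,4-diethoxy-3-iodobut-2-en-1-ol
Product: 5 1-({[(2Z)-4,4-diethoxy-3-iodobut-2-en-1-yl]oxy}methyl)-4-methoxybenzene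
Conditions: NaH, PMBCl, TBAI (cat.), THF/DMF, 0 °C → rt
Reagents that add atoms: 4-methoxybenzyl chloride, COc1ccc(CCl)cc1
Why: Williamson etherification of the primary alkoxide; the low temperature avoids dehydroiodination of the vinyl iodide.

Step 4
Reactants: 6 squaric acid
Product: 7 diallyl squarate (3,4-bis(allyloxy)cyclobut-3-ene-1,2-dione)
Conditions: allyl alcohol–toluene, Dean–Stark, reflux
Reagents that add atoms: allyl alcohol, C=CCO
Why: Squaric acid is a strong vinylogous diacid that catalyses its own Fischer-type esterification, and azeotropic removal of water drives diester formation.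

Step 5
Reactants: 7 diallyl squarate; 8 tributyl[(methoxymethoxy)methyl]stannane
Product: 11 3-(allyloxy)-4-[(methoxymethoxy)methyl]cyclobut-3-ene-1,2-dione, via (methoxymethoxy)methyllithium 9 (not isolated), via lithium alkoxide adduct 10 (not isolated)
Conditions: 8, n-BuLi, THF, −78 °C; add to 7, THF, −78 °C; TFAA, −78 → 0 °C; aq. NH4Cl
Reagents that add atoms: none
Why: Tin–lithium exchange gives the α-alkoxymethyllithium 9 (MOM is used because an α-silyloxymethyllithium would undergo retro-Brook rearrangement), which adds 1,2 to one squarate carbonyl; trifluoroacetylation of alkoxide 10 and ionisation with loss of one allyloxy group as allyl trifluoroacetate unveils the second carbonyl (squarate-to-cyclobutenedione homologation).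

Step 6
Reactants: 5 PMB-protected (Z)-vinyl iodide; 11 3-(allyloxy)-4-[(methoxymethoxy)methyl]cyclobut-3-ene-1,2-dione
Product: 14 racemic 3-(allyloxy)-4-[(tert-butyldimethylsilyl)oxy]-4-[(2E)-1,1-diethoxy-4-[(4-methoxybenzyl)oxy]but-2-en-2-yl]-2-[(methoxymethoxy)methyl]cyclobut-2-en-1-one, via vinyllithium 12 (not isolated), via tertiary lithium alkoxide 13 (not isolated)
Conditions: 5, t-BuLi (2.1 equiv), Et2O, −78 °C; add to 11, THF, −78 °C; TBSOTf, −78 → −20 °C
Reagents that add atoms: tert-butyldimethylsilyl trifluoromethanesulfonate, CC(C)(C)[Si](C)(C)OS(=O)(=O)C(F)(F)F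
Why: Iodine–lithium exchange keeps the alkene geometry and gives the acetal- and ether-chelated vinyllithium 12, which adds to the ketone-like carbonyl next to the allyloxy-bearing carbon (the other carbonyl is deactivated as a vinylogous ester), and the tertiary alkoxide 13 is silylated in situ; the carbinol stereocentre forms racemic and is erased in step 7.

Step 7
Reactants: 14 racemic 4-alkenyl-4-silyloxycyclobutenone
Product: 17 3-(allyloxy)-4-[(tert-butyldimethylsilyl)oxy]-5-(diethoxymethyl)-6-{[(4-methoxybenzyl)oxy]methyl}-2-[(methoxymethoxy)methyl]phenol, via dienylketene 15 (not isolated), via cyclohexa-2,4-dienone 16 (not isolated)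
Conditions: PhMe (0.02 M, degassed), 110 °C
Reagents that add atoms: none
Why: Thermal conrotatory 4π-electrocyclic opening of the C1–C4 bond gives dienylketene 15; the donor OTBS group rotates outward and so places the alkenyl arm cis to the ketene, which closes by thermal disrotatory 6π-electrocyclisation (new bond between the ketene carbon and the alkene CH carbon, closing ring B) to dienone 16, and enolisation of its one sp3 C–H gives the arene; this is the Moore rearrangement of 4-alkenyl-4-oxycyclobutenones. The single new skeletal bond is C(OH)–C(CH2OPMB), and no stereocentre remains because the carbinol carbon of 14 and the transient sp3 carbon of 16 both become arene carbons. The selectivity needed is positional: the ring order O-allyl, CH2OMOM, OH, CH2OPMB, CH(OEt)2, OTBS is written into the connectivity of 14 (ketene carbon becomes the free phenol flanked by both CH2O carbons, carbinol carbon becomes the silyl ether next to the acetal carbon), so no arene substitution rule is involved. The CH2OPMB group sits on the inward position of the alkene terminus, which the sterically undemanding sp ketene carbon should tolerate, and the silyl group keeps the two para oxygens distinct. At 110 °C the cascade should outrun Claisen shift of the allyl enol ether and capture of the ketene by the allyl alkene.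

Step 8
Reactants: 17 ring-B phenol
Product: 18 tert-butyl{2-(allyloxy)-4-(benzyloxy)-6-(diethoxymethyl)-5-{[(4-methoxybenzyl)oxy]methyl}-3-[(methoxymethoxy)methyl]phenoxy}dimethylsilane
Conditions: NaH, BnBr, TBAI (cat.), DMF, 0 °C
Reagents that add atoms: benzyl bromide, BrCc1ccccc1
Why: Williamson etherification of the sodium phenoxide; without a nucleophilic oxygen base the para aryl silyl ether, the acetal and the allyl ether are left alone.

Step 9
Reactants: 19 3-fluoro-5-methylphenol
Product: 20 4-bromo-3-fluoro-5-methylphenol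
Conditions: NBS, MeCN, 0 °C
Reagents that add atoms: N-bromosuccinimide, O=C1CCC(=O)N1Br
Why: Electrophilic aromatic bromination directed para by the hydroxyl group, as with other 3,5-disubstituted phenols.

Step 10
Reactants: 20 4-bromo-3-fluoro-5-methylphenol
Product: 21 5-(benzyloxy)-2-bromo-1-fluoro-3-methylbenzene
Conditions: BnBr, K2CO3, DMF, rt
Reagents that add atoms: benzyl bromide, BrCc1ccccc1
Why: Williamson etherification of the phenoxide.

Step 11
Reactants: 21 5-(benzyloxy)-2-bromo-1-fluoro-3-methylbenzene
Product: 23 6-(benzyloxy)-3-bromo-2-fluoro-4-methylbenzaldehyde, via aryllithium 22 (not isolated)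
Conditions: LDA, THF, −78 °C; DMF; 1 M HCl
Reagents that add atoms: N,N-dimethylformamide, CN(C)C=O
Why: Directed ortho-metalation: LDA removes the most acidic ring proton, the one flanked by fluorine and the benzyloxy group, without bromine–lithium exchange, and aryllithium 22 is formylated by DMF.

Step 12
Reactants: 23 6-(benzyloxy)-3-bromo-2-fluoro-4-methylbenzaldehyde
Product: 26 4-(benzyloxy)-2-fluoro-3-formyl-6-methylbenzoic acid, via lithium α-amino alkoxide 24 (not isolated), via aryllithium 25 (not isolated)
Conditions: LiN(Me)CH2CH2NMe2, THF, −78 → −20 °C; n-BuLi, −78 °C; CO2, −78 °C → rt; 1 M HCl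
Reagents that add atoms: carbon dioxide, O=C=O
Why: In situ protection of the aldehyde as α-amino alkoxide 24 allows bromine–lithium exchange at −78 °C, where the ortho-fluoro aryllithium 25 does not eliminate LiF, and carboxylation with acid work-up returns the aldehyde beside the new acid.

Step 13
Reactants: 26 4-(benzyloxy)-2-fluoro-3-formyl-6-methylbenzoic acid
Product: 27 allyl 4-(benzyloxy)-2-fluoro-3-formyl-6-methylbenzoate
Conditions: allyl bromide, KHCO3, DMF, rt
Reagents that add atoms: allyl bromide, C=CCBr
Why: SN2 alkylation of the carboxylate under weakly basic conditions at room temperature, which leaves the activated fluoride and the aldehyde alone.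

Step 14
Reactants: 18 ring-B aryl silyl ether; 27 allyl 4-(benzyloxy)-2-fluoro-3-formyl-6-methylbenzoate
Product: 29 allyl 2-{2-(allyloxy)-4-(benzyloxy)-6-(diethoxymethyl)-5-{[(4-methoxybenzyl)oxy]methyl}-3-[(methoxymethoxy)methyl]phenoxy}-4-(benzyloxy)-3-formyl-6-methylbenzoate, via caesium phenoxide 28 (not isolated)
Conditions: CsF, DMF, rt → 50 °C
Reagents that add atoms: none
Why: Fluoride cleaves the aryl silyl ether to phenoxide 28, which displaces the fluoride activated by the ortho formyl and ortho ester groups (SNAr through a Meisenheimer adduct); the fluoride released keeps the desilylation going, and the alkyl ethers, acetal and esters are inert.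

Step 15
Reactants: 29 diaryl ether aldehyde
Product: 30 the corresponding ring-A benzylic alcohol (3-(hydroxymethyl) in place of 3-formyl)
Conditions: NaBH4, THF/MeOH, 0 °C
Reagents that add atoms: none
Why: Chemoselective borohydride reduction of the aryl aldehyde; the di-ortho-substituted allyl benzoate is not reduced at 0 °C.

Step 16
Reactants: 30 ring-A benzylic alcohol
Product: 31 its methoxymethyl ether (ring-A 3-[(methoxymethoxy)methyl])
Conditions: MOMCl, iPr2NEt, CH2Cl2, 0 °C → rt
Reagents that add atoms: chloromethyl methyl ether, COCCl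
Why: O-Alkylation with the chloromethyl ether under amine base (MOM protection) masks the new benzylic alcohol against the later oxidation.

Step 17
Reactants: 31 allyl ether allyl ester
Product: 32 4-(benzyloxy)-2-{4-(benzyloxy)-6-(diethoxymethyl)-2-hydroxy-5-{[(4-methoxybenzyl)oxy]methyl}-3-[(methoxymethoxy)methyl]phenoxy}-3-[(methoxymethoxy)methyl]-6-methylbenzoic acid
Conditions: Pd(PPh3)4 (cat.), morpholine, THF, rt; pH 5 buffer
Reagents that add atoms: none
Why: Tsuji–Trost deallylation: Pd(0) ionises both the aryl allyl ether and the allyl ester to π-allyl palladium, which morpholine captures, while PMB, benzyl, MOM and acetal groups are inert.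

Step 18
Reactants: 32 hydroxy acid
Product: 33 3,8-bis(benzyloxy)-6-(diethoxymethyl)-7-{[(4-methoxybenzyl)oxy]methyl}-4,9-bis[(methoxymethoxy)methyl]-1-methyl-11H-dibenzo[b,e][1,4]dioxepin-11-one
Conditions: EDC·HCl, DMAP, CH2Cl2 (0.005 M), rt
Reagents that add atoms: none
Why: Carbodiimide activation (Steglich conditions) of the benzoic acid and attack by the only phenol within reach closes the seven-membered lactone of the depsidone; high dilution suppresses dimers.

Step 19
Reactants: 33 protected depsidone
Product: 34 the 7-(hydroxymethyl) depsidone (PMB removed)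
Conditions: DDQ, CH2Cl2/pH 7 buffer, 0 °C → rt
Reagents that add atoms: none
Why: DDQ removes the p-methoxybenzyl group by hydride abstraction and hydrolysis of the oxocarbenium ion, leaving benzyl ethers, MOM ethers and the acetal intact in the buffered medium.

Step 20
Reactants: 34 7-(hydroxymethyl) depsidone
Product: 35 the depsidone 7-carbaldehyde
Conditions: Dess–Martin periodinane, NaHCO3, CH2Cl2, 0 °C → rt
Reagents that add atoms: none
Why: Dess–Martin oxidation of the benzylic alcohol to the aldehyde under buffered, non-acidic conditions.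

Step 21
Reactants: 35 depsidone 7-carbaldehyde
Product: 37 racemic depsidone-fused 3-hydroxyphthalide (lactone carbonyl on C7, CH(OH) on C6; phenols benzylated, both CH2OH groups as MOM ethers), via 7-carboxylic acid 36 (not isolated)
Conditions: NaClO2, NaH2PO4, 2-methyl-2-butene, t-BuOH/THF/H2O, 0 °C → rt; Na2SO3; then 2 M HCl/THF, rt
Reagents that add atoms: sodium chlorite, [Na+].[O-]Cl=O; water, O
Why: Pinnick oxidation gives acid 36, and dilute acid then hydrolyses the neighbouring diethyl acetal so that the formyl acid closes to the 3-hydroxyphthalide (ring–chain tautomerism), formed racemic; the alkyl MOM ethers, benzyl ethers and aryl lactone tolerate dilute acid at room temperature.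

Step 22
Reactants: 37 racemic 3-hydroxyphthalide
Product: 38 (R)-benzyl carbonate of the lactol (same spatial arrangement as the (S)-lactol of the target)
Conditions: (BnOCO)2O, chiral isothiourea (HyperBTM, enantiomer selected for the (R)-carbonate, 10 mol%), iPr2NEt, PhMe/CH2Cl2, −40 °C
Reagents that add atoms: dibenzyl dicarbonate, O=C(OCc1ccccc1)OC(=O)OCc1ccccc1
Why: Proposed new method: the chiral Lewis base is alkoxycarbonylated by the dicarbonate to an N-(benzyloxycarbonyl) isothiouronium ion that should transfer the Cbz group to one lactol enantiomer faster than to the other, while iPr2NEt interconverts the lactol enantiomers through the ring-opened formyl carboxylate so that all material can funnel to the (R)-carbonate (the descriptor differs from the target only because the carbonate oxygen outranks the ring oxygen); the closest known reaction type is the acylative dynamic kinetic resolution of 3-hydroxyphthalides with carboxylic anhydrides under chiral nucleophilic catalysis, extended here to a pyrocarbonate donor.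

Step 23
Reactants: 38 (R)-benzyl carbonate
Product: 39 (R)-benzyl carbonate with both hydroxymethyl groups free (phenols still benzylated)
Conditions: 2 M H2SO4, THF/H2O, 45 °C
Reagents that add atoms: none
Why: Acid-catalysed hydrolysis of the two alkyl MOM ethers; because both phenols are still benzylated no cyclic formal can form, and the acylal-type carbonate and aryl lactone are expected to withstand aqueous acid, so the stereocentre is untouched.

Step 24
Reactants: 39 (R)-benzyl carbonate diol
Product: 40 target, the (S)-lactol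
Conditions: H2 (1 atm), 10% Pd/C, EtOAc/THF, rt, short contact time
Reagents that add atoms: none
Why: Hydrogenolysis cleaves the two aryl benzyl ethers and the benzyl carbonate, whose carbonic acid half-ester loses CO2 to free the lactol OH without breaking a bond at the stereocentre (retention; the descriptor becomes S only through the CIP change), under neutral aprotic conditions that should not open the lactol.

**Compound list**

1 | 3,3-diethoxyprop-1-yne | C#CC(OCC)OCC | starting material
2 | formaldehyde (used as paraformaldehyde) | C=O | starting material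
3 | 4,4-diethoxybut-2-yn-1-ol | OCC#CC(OCC)OCC | intermediate
4 | (2Z)-4,4-diethoxy-3-iodobut-2-en-1-ol | OC/C=C(\I)C(OCC)OCC | intermediate
5 | 1-({[(2Z)-4,4-diethoxy-3-iodobut-2-en-1-yl]oxy}methyl)-4-methoxybenzene | COc1ccc(COC/C=C(\I)C(OCC)OCC)cc1 | intermediate
6 | squaric acid (3,4-dihydroxycyclobut-3-ene-1,2-dione) | OC1=C(O)C(=O)C1=O | starting material
7 | diallyl squarate (3,4-bis(allyloxy)cyclobut-3-ene-1,2-dione) | C=CCOC1=C(OCC=C)C(=O)C1=O | intermediate
8 | tributyl[(methoxymethoxy)methyl]stannane | CCCC[Sn](CCCC)(CCCC)COCOC | starting material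
9 | (methoxymethoxy)methyllithium | [Li]COCOC | intermediate
10 | lithium alkoxide of racemic 2,3-bis(allyloxy)-4-hydroxy-4-[(methoxymethoxy)methyl]cyclobut-2-en-1-one | C=CCOC1=C(OCC=C)C(O[Li])(COCOC)C1=O | intermediate
11 | 3-(allyloxy)-4-[(methoxymethoxy)methyl]cyclobut-3-ene-1,2-dione | C=CCOC1=C(COCOC)C(=O)C1=O | intermediate
12 | [(2E)-1,1-diethoxy-4-[(4-methoxybenzyl)oxy]but-2-en-2-yl]lithium (lithium cis to CH2OPMB) | [Li]/C(=C\COCc1ccc(OC)cc1)C(OCC)OCC | intermediate
13 | lithium alkoxide of racemic 3-(allyloxy)-4-[(2E)-1,1-diethoxy-4-[(4-methoxybenzyl)oxy]but-2-en-2-yl]-4-hydroxy-2-[(methoxymethoxy)methyl]cyclobut-2-en-1-one | O=C1C(COCOC)=C(OCC=C)C1(O[Li])/C(=C\COCc1ccc(OC)cc1)C(OCC)OCC | intermediate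
14 | racemic 3-(allyloxy)-4-[(tert-butyldimethylsilyl)oxy]-4-[(2E)-1,1-diethoxy-4-[(4-methoxybenzyl)oxy]but-2-en-2-yl]-2-[(methoxymethoxy)methyl]cyclobut-2-en-1-one | O=C1C(COCOC)=C(OCC=C)C1(O[Si](C)(C)C(C)(C)C)/C(=C\COCc1ccc(OC)cc1)C(OCC)OCC | intermediate
15 | dienylketene from ring opening of 14 (OTBS outward, alkenyl arm cis to the ketene) | O=C=C(COCOC)\C(OCC=C)=C(O[Si](C)(C)C(C)(C)C)/C(=C\COCc1ccc(OC)cc1)C(OCC)OCC | intermediate
16 | racemic 3-(allyloxy)-4-[(tert-butyldimethylsilyl)oxy]-5-(diethoxymethyl)-6-{[(4-methoxybenzyl)oxy]methyl}-2-[(methoxymethoxy)methyl]cyclohexa-2,4-dien-1-one | O=C1C(COCOC)=C(OCC=C)C(O[Si](C)(C)C(C)(C)C)=C(C(OCC)OCC)C1COCc1ccc(OC)cc1 | intermediate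
17 | 3-(allyloxy)-4-[(tert-butyldimethylsilyl)oxy]-5-(diethoxymethyl)-6-{[(4-methoxybenzyl)oxy]methyl}-2-[(methoxymethoxy)methyl]phenol | Oc1c(COCOC)c(OCC=C)c(O[Si](C)(C)C(C)(C)C)c(C(OCC)OCC)c1COCc1ccc(OC)cc1 | intermediate
18 | tert-butyl{2-(allyloxy)-4-(benzyloxy)-6-(diethoxymethyl)-5-{[(4-methoxybenzyl)oxy]methyl}-3-[(methoxymethoxy)methyl]phenoxy}dimethylsilane | c1ccccc1COc1c(COCOC)c(OCC=C)c(O[Si](C)(C)C(C)(C)C)c(C(OCC)OCC)c1COCc1ccc(OC)cc1 | intermediate
19 | 3-fluoro-5-methylphenol | Cc1cc(O)cc(F)c1 | starting material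
20 | 4-bromo-3-fluoro-5-methylphenol | Cc1cc(O)cc(F)c1Br | intermediate
21 | 5-(benzyloxy)-2-bromo-1-fluoro-3-methylbenzene | Cc1cc(OCc2ccccc2)cc(F)c1Br | intermediate
22 | [6-(benzyloxy)-3-bromo-2-fluoro-4-methylphenyl]lithium | Cc1cc(OCc2ccccc2)c([Li])c(F)c1Br | intermediate
23 | 6-(benzyloxy)-3-bromo-2-fluoro-4-methylbenzaldehyde | Cc1cc(OCc2ccccc2)c(C=O)c(F)c1Br | intermediate
24 | lithium α-amino alkoxide of 23 with N,N,N'-trimethylethylenediamine | Cc1cc(OCc2ccccc2)c(C(O[Li])N(C)CCN(C)C)c(F)c1Br | intermediate
25 | aryllithium from bromine–lithium exchange of 24 | Cc1cc(OCc2ccccc2)c(C(O[Li])N(C)CCN(C)C)c(F)c1[Li] | intermediate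
26 | 4-(benzyloxy)-2-fluoro-3-formyl-6-methylbenzoic acid | Cc1cc(OCc2ccccc2)c(C=O)c(F)c1C(=O)O | intermediate
27 | allyl 4-(benzyloxy)-2-fluoro-3-formyl-6-methylbenzoate | Cc1cc(OCc2ccccc2)c(C=O)c(F)c1C(=O)OCC=C | intermediate
28 | caesium 2-(allyloxy)-4-(benzyloxy)-6-(diethoxymethyl)-5-{[(4-methoxybenzyl)oxy]methyl}-3-[(methoxymethoxy)methyl]phenoxide | [Cs+].[O-]c1c(OCC=C)c(COCOC)c(OCc2ccccc2)c(COCc2ccc(OC)cc2)c1C(OCC)OCC | intermediate
29 | allyl 2-{2-(allyloxy)-4-(benzyloxy)-6-(diethoxymethyl)-5-{[(4-methoxybenzyl)oxy]methyl}-3-[(methoxymethoxy)methyl]phenoxy}-4-(benzyloxy)-3-formyl-6-methylbenzoate | C=CCOc1c(COCOC)c(OCc2ccccc2)c(COCc2ccc(OC)cc2)c(C(OCC)OCC)c1Oc1c(C=O)c(OCc2ccccc2)cc(C)c1C(=O)OCC=C | intermediate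
30 | allyl 2-{2-(allyloxy)-4-(benzyloxy)-6-(diethoxymethyl)-5-{[(4-methoxybenzyl)oxy]methyl}-3-[(methoxymethoxy)methyl]phenoxy}-4-(benzyloxy)-3-(hydroxymethyl)-6-methylbenzoate | C=CCOc1c(COCOC)c(OCc2ccccc2)c(COCc2ccc(OC)cc2)c(C(OCC)OCC)c1Oc1c(CO)c(OCc2ccccc2)cc(C)c1C(=O)OCC=C | intermediate
31 | allyl 2-{2-(allyloxy)-4-(benzyloxy)-6-(diethoxymethyl)-5-{[(4-methoxybenzyl)oxy]methyl}-3-[(methoxymethoxy)methyl]phenoxy}-4-(benzyloxy)-3-[(methoxymethoxy)methyl]-6-methylbenzoate | C=CCOc1c(COCOC)c(OCc2ccccc2)c(COCc2ccc(OC)cc2)c(C(OCC)OCC)c1Oc1c(COCOC)c(OCc2ccccc2)cc(C)c1C(=O)OCC=C | intermediate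
32 | 4-(benzyloxy)-2-{4-(benzyloxy)-6-(diethoxymethyl)-2-hydroxy-5-{[(4-methoxybenzyl)oxy]methyl}-3-[(methoxymethoxy)methyl]phenoxy}-3-[(methoxymethoxy)methyl]-6-methylbenzoic acid | Oc1c(COCOC)c(OCc2ccccc2)c(COCc2ccc(OC)cc2)c(C(OCC)OCC)c1Oc1c(COCOC)c(OCc2ccccc2)cc(C)c1C(=O)O | intermediate
33 | 3,8-bis(benzyloxy)-6-(diethoxymethyl)-7-{[(4-methoxybenzyl)oxy]methyl}-4,9-bis[(methoxymethoxy)methyl]-1-methyl-11H-dibenzo[b,e][1,4]dioxepin-11-one | Cc1cc(OCc3ccccc3)c(COCOC)c2c1C(=O)Oc1c(COCOC)c(OCc3ccccc3)c(COCc3ccc(OC)cc3)c(C(OCC)OCC)c1O2 | intermediate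
34 | 3,8-bis(benzyloxy)-6-(diethoxymethyl)-7-(hydroxymethyl)-4,9-bis[(methoxymethoxy)methyl]-1-methyl-11H-dibenzo[b,e][1,4]dioxepin-11-one | Cc1cc(OCc3ccccc3)c(COCOC)c2c1C(=O)Oc1c(COCOC)c(OCc3ccccc3)c(CO)c(C(OCC)OCC)c1O2 | intermediate
35 | 3,8-bis(benzyloxy)-6-(diethoxymethyl)-4,9-bis[(methoxymethoxy)methyl]-1-methyl-11-oxo-11H-dibenzo[b,e][1,4]dioxepine-7-carbaldehyde | Cc1cc(OCc3ccccc3)c(COCOC)c2c1C(=O)Oc1c(COCOC)c(OCc3ccccc3)c(C=O)c(C(OCC)OCC)c1O2 | intermediate
36 | 3,8-bis(benzyloxy)-6-(diethoxymethyl)-4,9-bis[(methoxymethoxy)methyl]-1-methyl-11-oxo-11H-dibenzo[b,e][1,4]dioxepine-7-carboxylic acid | Cc1cc(OCc3ccccc3)c(COCOC)c2c1C(=O)Oc1c(COCOC)c(OCc3ccccc3)c(C(=O)O)c(C(OCC)OCC)c1O2 | intermediate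
37 | racemic depsidone-fused 3-hydroxyphthalide, both phenols as benzyl ethers and both CH2OH groups as MOM ethers | Cc1cc(OCc4ccccc4)c(COCOC)c2c1C(=O)Oc1c(COCOC)c(OCc4ccccc4)c3c(c1O2)C(O)OC3=O | intermediate
38 | (R)-benzyl carbonate of lactol 37 | Cc1cc(OCc4ccccc4)c(COCOC)c2c1C(=O)Oc1c(COCOC)c(OCc4ccccc4)c3c(c1O2)[C@@H](OC(=O)OCc1ccccc1)OC3=O | intermediate
39 | (R)-benzyl carbonate with both hydroxymethyl groups free and both phenols as benzyl ethers | Cc1cc(OCc4ccccc4)c(CO)c2c1C(=O)Oc1c(CO)c(OCc4ccccc4)c3c(c1O2)[C@@H](OC(=O)OCc1ccccc1)OC3=O | intermediate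
40 | target CNP0155661.1, (S)-configured lactol | Cc1cc(O)c(CO)c2c1C(=O)Oc1c(CO)c(O)c3c(c1O2)[C@@H](O)OC3=O | target

**Step count and risks**

Total step count: 24. Longest linear sequence: 17 steps (steps 1, 2, 3, 6, 7, 8, 14–24).

Steps most likely to fail:

1. Step 22 (Proposed new method). The alkoxycarbonyl transfer may discriminate the lactol enantiomers poorly, or an uncatalysed pathway through the ring-opened formyl carboxylate may compete, so that the carbonate forms with low enantiomeric purity. Fallback with known chemistry: setting out from 37, benzyl chloroformate and pyridine in CH2Cl2 give the racemic benzyl carbonate F1. The carbonate is configurationally stable, so preparative chromatography on a chiral stationary phase separates the (R)-enantiomer, which is 38, from the (S)-benzyl carbonate F2, and the route continues from 38.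

2. Step 14. Attack of the doubly ortho-substituted phenoxide on a fluoride that is itself flanked by formyl and ester groups may be too slow (steric congestion at both partners), so that the phenoxide is lost to aldehyde addition and decomposition. Fallback: setting out from 18 and aldehyde 23, whose fluoride is flanked by the formyl group and a compact bromine instead of the ester, CsF in DMF at 60–80 °C should give the diaryl ether bromo aldehyde F3. NaBH4 then gives the benzylic alcohol F4, MOMCl/iPr2NEt gives the MOM ether F5, and Pd(PPh3)4/morpholine frees the ring-B phenol F6. Palladium-catalysed carbonylative lactonisation of F6 (Pd(OAc)2, Xantphos, CO 1 atm, Et3N, toluene, 100 °C; aryl bromide to acyl palladium, captured by the phenol) installs the carboxyl carbon and closes the seven-membered lactone in one operation, coming back to the route at 33.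

3. Step 24. Hydrogenolysis may go on to cleave the benzylic C–O bonds of the two hydroxymethyl groups or of the lactol during the time the two aryl benzyl ethers need, and the freed lactol may lose configurational purity on prolonged contact with the catalyst. Fallback: setting out from 39, the aryl benzyl ethers are cleaved without hydrogen by BCl3 with pentamethylbenzene as cation scavenger (CH2Cl2, −78 °C, quenched cold) to give the bis-phenol benzyl carbonate F7. Only the benzyl carbonate is then removed by a brief hydrogenolysis (Pd/C, H2, EtOAc), coming back at 40.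

**Further compounds**

F1 | step 22 | racemic benzyl carbonate of lactol 37 | Cc1cc(OCc4ccccc4)c(COCOC)c2c1C(=O)Oc1c(COCOC)c(OCc4ccccc4)c3c(c1O2)C(OC(=O)OCc1ccccc1)OC3=O
F2 | step 22 | (S)-benzyl carbonate, enantiomer of 38 | Cc1cc(OCc4ccccc4)c(COCOC)c2c1C(=O)Oc1c(COCOC)c(OCc4ccccc4)c3c(c1O2)[C@H](OC(=O)OCc1ccccc1)OC3=O
F3 | step 14 | 2-{2-(allyloxy)-4-(benzyloxy)-6-(diethoxymethyl)-5-{[(4-methoxybenzyl)oxy]methyl}-3-[(methoxymethoxy)methyl]phenoxy}-6-(benzyloxy)-3-bromo-4-methylbenzaldehyde | C=CCOc1c(COCOC)c(OCc2ccccc2)c(COCc2ccc(OC)cc2)c(C(OCC)OCC)c1Oc1c(C=O)c(OCc2ccccc2)cc(C)c1Br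
F4 | step 14 | benzylic alcohol from reduction of F3 | C=CCOc1c(COCOC)c(OCc2ccccc2)c(COCc2ccc(OC)cc2)c(C(OCC)OCC)c1Oc1c(CO)c(OCc2ccccc2)cc(C)c1Br
F5 | step 14 | methoxymethyl ether of F4 | C=CCOc1c(COCOC)c(OCc2ccccc2)c(COCc2ccc(OC)cc2)c(C(OCC)OCC)c1Oc1c(COCOC)c(OCc2ccccc2)cc(C)c1Br
F6 | step 14 | ring-B phenol from deallylation of F5 | Oc1c(COCOC)c(OCc2ccccc2)c(COCc2ccc(OC)cc2)c(C(OCC)OCC)c1Oc1c(COCOC)c(OCc2ccccc2)cc(C)c1Br
F7 | step 24 | (R)-benzyl carbonate of the target lactol, both phenols and both hydroxymethyl groups free | Cc1cc(O)c(CO)c2c1C(=O)Oc1c(CO)c(O)c3c(c1O2)[C@@H](OC(=O)OCc1ccccc1)OC3=O
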